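**Retrosynthetic overview**
1. Locants: the decalin is numbered as the octahydronaphthalene (ring A = C4a, C5, C6, C7, C8, C8a; ring B = C1 to C4, C4a, C8a), the dioxane as O1, O2, C3 to C6; side-chain carbons carry these locants throughout.
2. End game: CO2H from CH2OH; the dioxane by SN2 of a C6 hydroperoxide on a C3 mesylate, the C6–OOH from invertive perhydrolysis of a C5–C6 epoxide that the C3 hydroxyl directs; the side chain from alkyne 18 (carboalumination) and epoxide 27 (Evans aldol).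
3. Ring A: two-carbon ring expansion of a 2,2-dimethylcyclobutanol whose carbinol carbon (future C8) is bonded to C8a of a ring B cyclohexene; C8–C5 breaks, C5–C4a forms, and the C8=C8a enolate is trapped as triflate and reduced.
4. Enabling feature: in ring A the quaternary gem-dimethyl carbon C5 sits next to the ring-fusion CH (C4a) and C8=C8a is the only alkene, so O–C8–C8a=C4a is an oxy-allyl relay over which tertiary C5 can shift from C8 to C4a, ending exactly as the C8=C8a double bond.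
5. Order of rings: ring B first (cyclohexenone; C2 and C1 by conjugate addition and enolate alkylations), then the cyclobutane is attached, ring A by ring expansion, the 1,2-dioxane last.

Key step: step 5

Remark (assumption): 2,2-dimethylcyclobutan-1-one (8) is taken as a purchasable building block.
Notation: Dec = (1R,2R,4aS)-1,2,5,5-tetramethyl-1,2,3,4,4a,5,6,7-octahydronaphthalen-1-yl; dioxane intermediates are numbered so that C3 carries the propyl side chain.

Step 1
Reactants: 1 cyclohex-2-en-1-one; 2 allyl acetate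
Product: 4 (2S,3R)-2-allyl-3-methylcyclohexan-1-one, via methylzinc enolate 3 (not isolated)
Conditions: Cu(OTf)2 (2 mol%), (R,S,S)-binaphthol bis(1-phenylethyl)amine phosphoramidite (4 mol%), Me2Zn, toluene, −30 °C; then 2, Pd(PPh3)4 (4 mol%), 0 °C
Reagents that add atoms: dimethylzinc (C[Zn]C)
Why: Copper-catalysed asymmetric conjugate addition sets C3 under ligand control (the ligand enantiomer is chosen to give the 3R enolate), and Tsuji–Trost allylation of the regiodefined zinc enolate should place the allyl group at C2 trans to the new methyl group.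

Step 2
Reactants: 4 (2S,3R)-2-allyl-3-methylcyclohexan-1-one
Product: 6 (2R,3R)-2-allyl-2,3-dimethylcyclohexan-1-one, via potassium enolate 5 (not isolated)
Conditions: t-BuOK, t-BuOH/THF, 0 °C to rt; MeI
Reagents that add atoms: iodomethane (CI)
Why: Alkylation of the more substituted (thermodynamic) enolate, in which MeI should enter axially on the face opposite to the pseudoaxial C3 methyl group, so that the new methyl is trans and the allyl group cis to the C3 methyl (quaternary centre by substrate control).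

Step 3
Reactants: 6 (2R,3R)-2-allyl-2,3-dimethylcyclohexan-1-one
Product: 7 N'-[(2R,3R)-2-allyl-2,3-dimethylcyclohexylidene]-2,4,6-triisopropylbenzenesulfonohydrazide
Conditions: 2,4,6-triisopropylbenzenesulfonohydrazide, HCl (cat.), MeCN, rt
Reagents that add atoms: 2,4,6-triisopropylbenzenesulfonohydrazide (NNS(=O)(=O)c1c(C(C)C)cc(C(C)C)cc1C(C)C)
Why: Acid-catalysed hydrazone condensation that touches no stereocentre and prepares the Shapiro reaction.

Step 4
Reactants: 7 N'-[(2R,3R)-2-allyl-2,3-dimethylcyclohexylidene]-2,4,6-triisopropylbenzenesulfonohydrazide; 8 2,2-dimethylcyclobutan-1-one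
Product: 10 1-[(5R,6R)-6-allyl-5,6-dimethylcyclohex-1-en-1-yl]-2,2-dimethylcyclobutan-1-ol (both carbinol epimers), via alkenyllithium 9 (not isolated)
Conditions: n-BuLi (2.1 equiv), TMEDA, THF/hexane, −78 to 0 °C; then 8, −78 to −20 °C; aq NH4Cl
Reagents that add atoms: none
Why: Shapiro reaction, regiospecific because only C6 of the ketone carries α-hydrogens, followed by 1,2-addition of the alkenyllithium to the strained ketone; the carbinol configuration is irrelevant because that carbon becomes sp2 in step 5.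

Step 5
Reactants: 10 1-[(5R,6R)-6-allyl-5,6-dimethylcyclohex-1-en-1-yl]-2,2-dimethylcyclobutan-1-ol
Product: 13 (4aS,7R,8R)-8-allyl-4,4,7,8-tetramethyl-2,3,4,4a,5,6,7,8-octahydronaphthalen-1-yl trifluoromethanesulfonate, via potassium alkoxide 11 (not isolated), via potassium enolate 12 (not isolated)
Conditions: KH (1.2 equiv), 18-crown-6 (1.2 equiv), THF, 0 to 50 °C; then PhNTf2, −78 to 0 °C
Reagents that add atoms: N-phenylbis(trifluoromethanesulfonimide) (O=S(=O)(N(c1ccccc1)S(=O)(=O)C(F)(F)F)C(F)(F)F)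
Why: Proposed new method: the potassium alkoxide weakens the strained C8–C5 bond (oxyanion effect, cyclobutane strain, tertiary C5), so C5 should leave C8 and rebond at C4a, the far end of the O–C8–C8a=C4a unit, in an anionic oxy-accelerated [1,3] shift (stepwise, through a caged ketyl/tertiary-alkyl pair) that delivers the cyclohexanone enolate 12 with its double bond at C8=C8a, which PhNTf2 traps on oxygen. The closest known reaction types are the alkoxide-accelerated vinylcyclobutane-to-cyclohexene rearrangement of 2-vinylcyclobutanols and the anionic two-carbon ring expansion of 1-vinylcycloalkenols; a 1-alkenylcyclobutanol with a plain tertiary alkyl migrating carbon is the untested substrate class. Ring A closes in a 6-endo-trig sense (C5 onto C4a, tether through C8), the four-membered ring growing by two atoms. The new stereocentre C4a is controlled by ring B: the C1 allyl group (pseudoaxial in the half-chair with equatorial C2 methyl) and the C2 methyl lie on one face, so C5 should add to the opposite face and leave H-4a cis to the allyl group. The step needs cleavage of C8–C5 and not C8–C7 (secured by the gem-dimethyl group), closure at C4a and not back at C8 (secured by strain release and enolate formation), and a C8=C8a enolate only (secured because it is formed there and trapped before it can equilibrate).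

Step 6
Reactants: 13 (4aS,7R,8R)-8-allyl-4,4,7,8-tetramethyl-2,3,4,4a,5,6,7,8-octahydronaphthalen-1-yl trifluoromethanesulfonate
Product: 14 (1R,2R,4aS)-1-allyl-1,2,5,5-tetramethyl-1,2,3,4,4a,5,6,7-octahydronaphthalene
Conditions: Pd(OAc)2 (5 mol%), PPh3 (10 mol%), HCO2H, n-Bu3N, DMF, 60 °C
Reagents that add atoms: none
Why: Palladium-catalysed formate reduction of the enol triflate (oxidative addition to zerovalent palladium, decarboxylation of formate, reductive elimination) replaces OTf by H without moving the double bond.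

Step 7
Reactants: 14 (1R,2R,4aS)-1-allyl-1,2,5,5-tetramethyl-1,2,3,4,4a,5,6,7-octahydronaphthalene
Product: 16 3-Dec-propan-1-ol, via B-alkyl-9-BBN adduct 15 (not isolated)
Conditions: 9-BBN, THF, 0 °C to rt; then aq NaOH, H2O2, 0 °C
Reagents that add atoms: hydrogen peroxide (OO)
Why: Hydroboration–oxidation, in which 9-BBN should add anti-Markovnikov to the monosubstituted alkene only, the trisubstituted ring A alkene next to the quaternary carbon being far slower.

Step 8
Reactants: 16 3-Dec-propan-1-ol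
Product: 17 3-Dec-propanal
Conditions: Dess–Martin periodinane, CH2Cl2, rt
Reagents that add atoms: none
Why: Dess–Martin oxidation of the primary alcohol to the aldehyde under neutral conditions that leave the alkene alone.

Step 9
Reactants: 17 3-Dec-propanal
Product: 18 (1R,2R,4aS)-1-(but-3-yn-1-yl)-1,2,5,5-tetramethyl-1,2,3,4,4a,5,6,7-octahydronaphthalene
Conditions: dimethyl (1-diazo-2-oxopropyl)phosphonate, K2CO3, MeOH, 0 °C to rt
Reagents that add atoms: dimethyl (1-diazo-2-oxopropyl)phosphonate (CC(=O)C(=[N+]=[N-])P(=O)(OC)OC)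
Why: Seyferth–Gilbert homologation with the Ohira–Bestmann reagent converts the aldehyde into the terminal alkyne with one added carbon (future C5).

Step 10
Reactants: 19 (4S)-4-benzyl-3-propanoyl-1,3-oxazolidin-2-one; 20 (benzyloxy)acetaldehyde
Product: 22 (4S)-4-benzyl-3-[(2S,3S)-4-(benzyloxy)-3-hydroxy-2-methylbutanoyl]-1,3-oxazolidin-2-one, via dibutylboron enolate 21 (not isolated)
Conditions: n-Bu2BOTf, i-Pr2NEt, CH2Cl2, 0 °C; then 20, −78 to 0 °C; then pH 7 buffer, MeOH, H2O2
Reagents that add atoms: none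
Why: Evans syn-aldol reaction, in which the Z-boron enolate reacts through a Zimmerman–Traxler chair on the face away from the benzyl group of the auxiliary and so sets the methyl-bearing carbon and the carbinol carbon syn under auxiliary control.

Step 11
Reactants: 22 (4S)-4-benzyl-3-[(2S,3S)-4-(benzyloxy)-3-hydroxy-2-methylbutanoyl]-1,3-oxazolidin-2-one
Product: 23 (2R,3S)-4-(benzyloxy)-2-methylbutane-1,3-diol
Conditions: LiBH4, MeOH (1 equiv), THF, 0 °C
Reagents that add atoms: none
Why: Reductive cleavage of the acyl oxazolidinone (hydride attack at the exocyclic carbonyl) frees the primary alcohol and the auxiliary without touching either stereocentre.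

Step 12
Reactants: 23 (2R,3S)-4-(benzyloxy)-2-methylbutane-1,3-diol
Product: 24 (2S,3R)-1-(benzyloxy)-4-[(tert-butyldiphenylsilyl)oxy]-3-methylbutan-2-ol
Conditions: TBDPSCl, imidazole, CH2Cl2, 0 °C
Reagents that add atoms: tert-butyl(chloro)diphenylsilane (CC(C)(C)[Si](Cl)(c1ccccc1)c1ccccc1)
Why: Silylation with the bulky chlorosilane should be selective for the primary hydroxyl.

Step 13
Reactants: 24 (2S,3R)-1-(benzyloxy)-4-[(tert-butyldiphenylsilyl)oxy]-3-methylbutan-2-ol
Product: 25 (2S,3R)-4-[(tert-butyldiphenylsilyl)oxy]-3-methylbutane-1,2-diol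
Conditions: H2 (1 atm), 10% Pd/C, EtOAc, rt
Reagents that add atoms: none
Why: Hydrogenolysis of the benzyl ether, to which the silyl ether is inert.

Step 14
Reactants: 25 (2S,3R)-4-[(tert-butyldiphenylsilyl)oxy]-3-methylbutane-1,2-diol
Product: 27 tert-butyl{(2R)-2-[(2S)-oxiran-2-yl]propoxy}diphenylsilane, via primary tosylate 26 (not isolated)
Conditions: NaH (2.2 equiv), 1-(p-toluenesulfonyl)imidazole, THF, 0 °C to rt
Reagents that add atoms: none
Why: Selective sulfonylation of the primary alkoxide followed by intramolecular Williamson closure (3-exo-tet) gives the terminal epoxide with retention at the secondary carbon, which is not a reacting centre.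

Step 15
Reactants: 18 (1R,2R,4aS)-1-(but-3-yn-1-yl)-1,2,5,5-tetramethyl-1,2,3,4,4a,5,6,7-octahydronaphthalene; 27 tert-butyl{(2R)-2-[(2S)-oxiran-2-yl]propoxy}diphenylsilane
Product: 30 (2R,3R,5E)-1-[(tert-butyldiphenylsilyl)oxy]-2,6-dimethyl-8-Dec-oct-5-en-3-ol, via alkenylalane 28 (not isolated), via lithium alanate 29 (not isolated)
Conditions: AlMe3, Cp2ZrCl2, CH2Cl2, 0 °C to rt; volatiles removed; n-BuLi, hexane, 0 °C; then 27, THF, −30 °C to rt
Reagents that add atoms: trimethylaluminium (C[Al](C)C)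
Why: Zirconium-catalysed carboalumination (Negishi) adds Me and Al syn across the alkyne with Me on the internal carbon, and the derived alanate opens the epoxide at its CH2 terminus with retention of alkene geometry, so the (E)-trisubstituted alkene forms and C3 keeps its configuration.

Step 16
Reactants: 30 (2R,3R,5E)-1-[(tert-butyldiphenylsilyl)oxy]-2,6-dimethyl-8-Dec-oct-5-en-3-ol
Product: 31 (2R,3R,5S,6S)-1-[(tert-butyldiphenylsilyl)oxy]-5,6-epoxy-2,6-dimethyl-8-Dec-octan-3-ol
Conditions: VO(acac)2 (5 mol%), t-BuOOH, CH2Cl2, 0 °C to rt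
Reagents that add atoms: tert-butyl hydroperoxide (CC(C)(C)OO)
Why: Hydroxyl-directed epoxidation of the homoallylic alcohol through a chair-like vanadate transition state (C3 substituent equatorial, alkene arm turned outward because of the methyl group cis to C4) should deliver oxygen to one face, setting C5 and C6, and should leave the non-directed ring A alkene alone.

Step 17
Reactants: 31 (2R,3R,5S,6S)-1-[(tert-butyldiphenylsilyl)oxy]-5,6-epoxy-2,6-dimethyl-8-Dec-octan-3-ol
Product: 32 (2R,3R,5S,6S)-1-[(tert-butyldiphenylsilyl)oxy]-5,6-epoxy-2,6-dimethyl-8-Dec-octan-3-yl methanesulfonate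
Conditions: MsCl, Et3N, CH2Cl2, 0 °C
Reagents that add atoms: methanesulfonyl chloride (CS(=O)(=O)Cl)
Why: Sulfonylation at oxygen activates C3 with retention and removes the hydroxyl that could otherwise open the epoxide.

Step 18
Reactants: 32 (2R,3R,5S,6S)-1-[(tert-butyldiphenylsilyl)oxy]-5,6-epoxy-2,6-dimethyl-8-Dec-octan-3-yl methanesulfonate
Product: 33 (2R,3R,5S,6R)-1-[(tert-butyldiphenylsilyl)oxy]-6-hydroperoxy-5-hydroxy-2,6-dimethyl-8-Dec-octan-3-yl methanesulfonate
Conditions: H2O2 (anhydrous, in Et2O), H3PMo12O40 (cat.), Et2O, rt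
Reagents that add atoms: hydrogen peroxide (OO)
Why: Molybdenum-catalysed perhydrolysis of the epoxide, in which H2O2 should open the activated epoxide at the more substituted carbon C6 in a borderline SN2 process with inversion, setting the tertiary peroxide centre.

Step 19
Reactants: 33 (2R,3R,5S,6R)-1-[(tert-butyldiphenylsilyl)oxy]-6-hydroperoxy-5-hydroxy-2,6-dimethyl-8-Dec-octan-3-yl methanesulfonate
Product: 34 (3S,5S,6R)-3-{(2R)-1-[(tert-butyldiphenylsilyl)oxy]propan-2-yl}-6-methyl-6-(2-Dec-ethyl)-1,2-dioxan-5-ol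
Conditions: CsOH·H2O (1.05 equiv), DMF, 0 °C
Reagents that add atoms: none
Why: Intramolecular alkylation of the hydroperoxide anion (the more acidic OH) by the secondary mesylate, a 6-exo-tet SN2 reaction, closes the 1,2-dioxane with inversion at C3.

Step 20
Reactants: 34 (3S,5S,6R)-3-{(2R)-1-[(tert-butyldiphenylsilyl)oxy]propan-2-yl}-6-methyl-6-(2-Dec-ethyl)-1,2-dioxan-5-ol
Product: 35 (3S,6R)-3-{(2R)-1-[(tert-butyldiphenylsilyl)oxy]propan-2-yl}-6-methyl-6-(2-Dec-ethyl)-3,6-dihydro-1,2-dioxine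
Conditions: Burgess reagent (MeO2CN−SO2N+Et3), toluene, 60 °C
Reagents that add atoms: none
Why: Burgess dehydration (syn elimination through the sulfamate ester) can only use a hydrogen on C4, because C6 is quaternary, so the 3,6-dihydro-1,2-dioxine is the only possible alkene.

Step 21
Reactants: 35 (3S,6R)-3-{(2R)-1-[(tert-butyldiphenylsilyl)oxy]propan-2-yl}-6-methyl-6-(2-Dec-ethyl)-3,6-dihydro-1,2-dioxine
Product: 36 (3S,6R)-3-{(2R)-1-[(tert-butyldiphenylsilyl)oxy]propan-2-yl}-6-methyl-6-(2-Dec-ethyl)-1,2-dioxane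
Conditions: KO2CN=NCO2K, AcOH, MeOH/CH2Cl2, 0 °C to rt
Reagents that add atoms: none
Why: Diimide reduction (concerted syn transfer of two hydrogens) saturates the cis-disubstituted ring alkene without cleaving the O–O bond and should spare the hindered trisubstituted ring A alkene.

Step 22
Reactants: 36 (3S,6R)-3-{(2R)-1-[(tert-butyldiphenylsilyl)oxy]propan-2-yl}-6-methyl-6-(2-Dec-ethyl)-1,2-dioxane
Product: 37 (2R)-2-[(3S,6R)-6-methyl-6-(2-Dec-ethyl)-1,2-dioxan-3-yl]propan-1-ol
Conditions: HF·pyridine, pyridine, THF, 0 °C to rt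
Reagents that add atoms: none
Why: Fluoride-mediated cleavage of the silyl ether under buffered, non-basic conditions that avoid Kornblum–DeLaMare cleavage of the dioxane.

Step 23
Reactants: 37 (2R)-2-[(3S,6R)-6-methyl-6-(2-Dec-ethyl)-1,2-dioxan-3-yl]propan-1-ol
Product: 39 mycaperoxide H, via aldehyde 38 (not isolated)
Conditions: TEMPO (cat.), PhI(OAc)2 (2.2 equiv), MeCN/H2O, rt
Reagents that add atoms: water (O)
Why: Oxoammonium (TEMPO/PhI(OAc)2) oxidation in wet acetonitrile takes the primary alcohol through the aldehyde hydrate to the acid under near-neutral conditions that should neither epimerise C2 nor touch the peroxide or the alkene.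

**Compound list**
1 | cyclohex-2-en-1-one | O=C1C=CCCC1 | starting material
2 | allyl acetate | CC(=O)OCC=C | starting material
3 | methylzinc (3R)-3-methylcyclohex-1-en-1-olate | C[Zn]OC1=C[C@H](C)CCC1 | intermediate
4 | (2S,3R)-2-allyl-3-methylcyclohexan-1-one | C=CC[C@@H]1C(=O)CCC[C@H]1C | intermediate
5 | potassium (3R)-2-allyl-3-methylcyclohex-1-en-1-olate | C=CCC1=C([O-])CCC[C@H]1C.[K+] | intermediate
6 | (2R,3R)-2-allyl-2,3-dimethylcyclohexan-1-one | C=CC[C@@]1(C)C(=O)CCC[C@H]1C | intermediate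
7 | N'-[(2R,3R)-2-allyl-2,3-dimethylcyclohexylidene]-2,4,6-triisopropylbenzenesulfonohydrazide | C=CC[C@@]1(C)C(=NNS(=O)(=O)c2c(C(C)C)cc(C(C)C)cc2C(C)C)CCC[C@H]1C | intermediate
8 | 2,2-dimethylcyclobutan-1-one | CC1(C)CCC1=O | starting material
9 | [(5R,6R)-6-allyl-5,6-dimethylcyclohex-1-en-1-yl]lithium | C=CC[C@@]1(C)C([Li])=CCC[C@H]1C | intermediate
10 | 1-[(5R,6R)-6-allyl-5,6-dimethylcyclohex-1-en-1-yl]-2,2-dimethylcyclobutan-1-ol (both carbinol epimers) | C=CC[C@@]1(C)C(C2(O)CCC2(C)C)=CCC[C@H]1C | intermediate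
11 | potassium 1-[(5R,6R)-6-allyl-5,6-dimethylcyclohex-1-en-1-yl]-2,2-dimethylcyclobutan-1-olate | C=CC[C@@]1(C)C(C2([O-])CCC2(C)C)=CCC[C@H]1C.[K+] | intermediate
12 | potassium (4aS,7R,8R)-8-allyl-4,4,7,8-tetramethyl-2,3,4,4a,5,6,7,8-octahydronaphthalen-1-olate | C=CC[C@@]1(C)C2=C([O-])CCC(C)(C)[C@@H]2CC[C@H]1C.[K+] | intermediate
13 | (4aS,7R,8R)-8-allyl-4,4,7,8-tetramethyl-2,3,4,4a,5,6,7,8-octahydronaphthalen-1-yl trifluoromethanesulfonate | C=CC[C@@]1(C)C2=C(OS(=O)(=O)C(F)(F)F)CCC(C)(C)[C@@H]2CC[C@H]1C | intermediate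
14 | (1R,2R,4aS)-1-allyl-1,2,5,5-tetramethyl-1,2,3,4,4a,5,6,7-octahydronaphthalene | C=CC[C@@]1(C)C2=CCCC(C)(C)[C@@H]2CC[C@H]1C | intermediate
15 | 9-(3-Dec-propyl)-9-borabicyclo[3.3.1]nonane | B1(CCC[C@@]2(C)C3=CCCC(C)(C)[C@@H]3CC[C@H]2C)C2CCCC1CCC2 | intermediate
16 | 3-Dec-propan-1-ol | OCCC[C@@]1(C)C2=CCCC(C)(C)[C@@H]2CC[C@H]1C | intermediate
17 | 3-Dec-propanal | O=CCC[C@@]1(C)C2=CCCC(C)(C)[C@@H]2CC[C@H]1C | intermediate
18 | (1R,2R,4aS)-1-(but-3-yn-1-yl)-1,2,5,5-tetramethyl-1,2,3,4,4a,5,6,7-octahydronaphthalene | C#CCC[C@@]1(C)C2=CCCC(C)(C)[C@@H]2CC[C@H]1C | intermediate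
19 | (4S)-4-benzyl-3-propanoyl-1,3-oxazolidin-2-one | CCC(=O)N1[C@@H](Cc2ccccc2)COC1=O | starting material
20 | (benzyloxy)acetaldehyde | O=CCOCc1ccccc1 | starting material
21 | dibutylboron (Z)-enolate of 19 | C/C=C(\OB(CCCC)CCCC)N1[C@@H](Cc2ccccc2)COC1=O | intermediate
22 | (4S)-4-benzyl-3-[(2S,3S)-4-(benzyloxy)-3-hydroxy-2-methylbutanoyl]-1,3-oxazolidin-2-one | C[C@H](C(=O)N1[C@@H](Cc2ccccc2)COC1=O)[C@H](O)COCc1ccccc1 | intermediate
23 | (2R,3S)-4-(benzyloxy)-2-methylbutane-1,3-diol | C[C@H](CO)[C@H](O)COCc1ccccc1 | intermediate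
24 | (2S,3R)-1-(benzyloxy)-4-[(tert-butyldiphenylsilyl)oxy]-3-methylbutan-2-ol | C[C@H](CO[Si](c1ccccc1)(c1ccccc1)C(C)(C)C)[C@H](O)COCc1ccccc1 | intermediate
25 | (2S,3R)-4-[(tert-butyldiphenylsilyl)oxy]-3-methylbutane-1,2-diol | C[C@H](CO[Si](c1ccccc1)(c1ccccc1)C(C)(C)C)[C@H](O)CO | intermediate
26 | (2S,3R)-4-[(tert-butyldiphenylsilyl)oxy]-2-hydroxy-3-methylbutyl 4-methylbenzenesulfonate | C[C@H](CO[Si](c1ccccc1)(c1ccccc1)C(C)(C)C)[C@H](O)COS(=O)(=O)c1ccc(C)cc1 | intermediate
27 | tert-butyl{(2R)-2-[(2S)-oxiran-2-yl]propoxy}diphenylsilane | C[C@H](CO[Si](c1ccccc1)(c1ccccc1)C(C)(C)C)[C@H]1CO1 | intermediate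
28 | [(1E)-2-methyl-4-Dec-but-1-en-1-yl]dimethylalumane | C[Al](C)/C=C(\C)CC[C@@]1(C)C2=CCCC(C)(C)[C@@H]2CC[C@H]1C | intermediate
29 | lithium butyl(dimethyl)[(1E)-2-methyl-4-Dec-but-1-en-1-yl]alanate | [Li+].CCCC[Al-](C)(C)/C=C(\C)CC[C@@]1(C)C2=CCCC(C)(C)[C@@H]2CC[C@H]1C | intermediate
30 | (2R,3R,5E)-1-[(tert-butyldiphenylsilyl)oxy]-2,6-dimethyl-8-Dec-oct-5-en-3-ol | C[C@H](CO[Si](c1ccccc1)(c1ccccc1)C(C)(C)C)[C@H](O)C/C=C(\C)CC[C@@]1(C)C2=CCCC(C)(C)[C@@H]2CC[C@H]1C | intermediate
31 | (2R,3R,5S,6S)-1-[(tert-butyldiphenylsilyl)oxy]-5,6-epoxy-2,6-dimethyl-8-Dec-octan-3-ol | C[C@H](CO[Si](c1ccccc1)(c1ccccc1)C(C)(C)C)[C@H](O)C[C@@H]1O[C@@]1(C)CC[C@@]2(C)C3=CCCC(C)(C)[C@@H]3CC[C@H]2C | intermediate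
32 | (2R,3R,5S,6S)-1-[(tert-butyldiphenylsilyl)oxy]-5,6-epoxy-2,6-dimethyl-8-Dec-octan-3-yl methanesulfonate | C[C@H](CO[Si](c1ccccc1)(c1ccccc1)C(C)(C)C)[C@H](OS(C)(=O)=O)C[C@@H]1O[C@@]1(C)CC[C@@]2(C)C3=CCCC(C)(C)[C@@H]3CC[C@H]2C | intermediate
33 | (2R,3R,5S,6R)-1-[(tert-butyldiphenylsilyl)oxy]-6-hydroperoxy-5-hydroxy-2,6-dimethyl-8-Dec-octan-3-yl methanesulfonate | C[C@H](CO[Si](c1ccccc1)(c1ccccc1)C(C)(C)C)[C@H](OS(C)(=O)=O)C[C@H](O)[C@](C)(OO)CC[C@@]1(C)C2=CCCC(C)(C)[C@@H]2CC[C@H]1C | intermediate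
34 | (3S,5S,6R)-3-{(2R)-1-[(tert-butyldiphenylsilyl)oxy]propan-2-yl}-6-methyl-6-(2-Dec-ethyl)-1,2-dioxan-5-ol | C[C@H](CO[Si](c1ccccc1)(c1ccccc1)C(C)(C)C)[C@@H]1C[C@H](O)[C@@](C)(CC[C@@]2(C)C3=CCCC(C)(C)[C@@H]3CC[C@H]2C)OO1 | intermediate
35 | (3S,6R)-3-{(2R)-1-[(tert-butyldiphenylsilyl)oxy]propan-2-yl}-6-methyl-6-(2-Dec-ethyl)-3,6-dihydro-1,2-dioxine | C[C@H](CO[Si](c1ccccc1)(c1ccccc1)C(C)(C)C)[C@@H]1C=C[C@@](C)(CC[C@@]2(C)C3=CCCC(C)(C)[C@@H]3CC[C@H]2C)OO1 | intermediate
36 | (3S,6R)-3-{(2R)-1-[(tert-butyldiphenylsilyl)oxy]propan-2-yl}-6-methyl-6-(2-Dec-ethyl)-1,2-dioxane | C[C@H](CO[Si](c1ccccc1)(c1ccccc1)C(C)(C)C)[C@@H]1CC[C@@](C)(CC[C@@]2(C)C3=CCCC(C)(C)[C@@H]3CC[C@H]2C)OO1 | intermediate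
37 | (2R)-2-[(3S,6R)-6-methyl-6-(2-Dec-ethyl)-1,2-dioxan-3-yl]propan-1-ol | C[C@H](CO)[C@@H]1CC[C@@](C)(CC[C@@]2(C)C3=CCCC(C)(C)[C@@H]3CC[C@H]2C)OO1 | intermediate
38 | (2S)-2-[(3S,6R)-6-methyl-6-(2-Dec-ethyl)-1,2-dioxan-3-yl]propanal | C[C@H](C=O)[C@@H]1CC[C@@](C)(CC[C@@]2(C)C3=CCCC(C)(C)[C@@H]3CC[C@H]2C)OO1 | intermediate
39 | mycaperoxide H, (2S)-2-[(3S,6R)-6-methyl-6-{2-[(1R,2R,4aS)-1,2,5,5-tetramethyl-1,2,3,4,4a,5,6,7-octahydronaphthalen-1-yl]ethyl}-1,2-dioxan-3-yl]propanoic acid | C[C@H](C(=O)O)[C@@H]1CC[C@@](C)(CC[C@@]2(C)C3=CCCC(C)(C)[C@@H]3CC[C@H]2C)OO1 | target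

**Step count and risks**
Total step count: 23. Longest linear sequence: 18 steps (steps 1 to 9 and 15 to 23).

Three steps most likely to fail:

1. Step 5 (the proposed new method). What may go wrong: the oxyanion-weakened cyclobutane may undergo cycloreversion (loss of isobutene) or open with hydrogen transfer instead of closing onto C4a, and C5 may add to the wrong face of C4a. Fallback with known chemistry, setting out from 10: a redox-neutral photoredox ring expansion by proton-coupled electron transfer ([Ir(dF(CF3)ppy)2(5,5'-d(CF3)bpy)]PF6, 2,4,6-collidine, blue light, CH2Cl2) would form the alkoxy radical, which opens by β-scission to the enone and the tertiary C5 radical. Because only one radical centre is then present, cycloreversion is not available; 6-endo radical conjugate addition at C4a and reduction–protonation would give the ketone (4aR,7R,8R)-8-allyl-4,4,7,8-tetramethyloctahydronaphthalen-1(2H)-one F1. Formation of the more substituted enol triflate under equilibrating conditions (Tf2O, 2,6-di-tert-butyl-4-methylpyridine, CH2Cl2) would return to the route at 13.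

2. Step 18. What may go wrong: ionisation at the tertiary carbon with loss of stereochemical fidelity, a hydride or alkyl shift of the activated epoxide, or oxidation of the ring A alkene by the peroxomolybdate. Fallback, setting out from 30: mesylation (MsCl, Et3N) would give (2R,3R,5E)-1-[(tert-butyldiphenylsilyl)oxy]-2,6-dimethyl-8-Dec-oct-5-en-3-yl methanesulfonate F2. Mukaiyama–Isayama hydroperoxysilylation (Co(thd)2 with thd = 2,2,6,6-tetramethylheptane-3,5-dionate, O2, Et3SiH, ClCH2CH2Cl) of the unhindered side-chain alkene, the ring A alkene being shielded by the quaternary C1, would give (2R,3R)-1-[(tert-butyldiphenylsilyl)oxy]-2,6-dimethyl-8-Dec-6-[(triethylsilyl)peroxy]octan-3-yl methanesulfonate F3 as both C6 epimers. Bu4NF at low temperature would free the peroxide anion, which closes the ring by SN2 at C3 to give 36 together with its epimer (3S,6S)-3-{(2R)-1-[(tert-butyldiphenylsilyl)oxy]propan-2-yl}-6-methyl-6-(2-Dec-ethyl)-1,2-dioxane F4, to be separated by chromatography. The route is rejoined at 36; steps 16 to 21 are bypassed, at the cost of stereocontrol at C6.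

3. Step 20. What may go wrong: the sulfamate may ionise and a group may shift from C6 toward a peroxycarbenium ion instead of the syn elimination, or the elimination may stall for lack of a well-aligned hydrogen. Fallback, setting out from 34: 1,1'-thiocarbonyldiimidazole and DMAP would give O-[(3S,5S,6R)-3-{(2R)-1-[(tert-butyldiphenylsilyl)oxy]propan-2-yl}-6-methyl-6-(2-Dec-ethyl)-1,2-dioxan-5-yl] 1H-imidazole-1-carbothioate F5. Barton–McCombie deoxygenation (Bu3SnH at high concentration, AIBN, toluene, 80 °C), in which hydrogen transfer should outrun attack of the C5 radical on the O–O bond, would give 36 directly, where the route is rejoined.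

Further compounds
F1 | step 5 | (4aR,7R,8R)-8-allyl-4,4,7,8-tetramethyloctahydronaphthalen-1(2H)-one (both C8a epimers) | C=CC[C@@]1(C)C2C(=O)CCC(C)(C)[C@@H]2CC[C@H]1C
F2 | step 18 | (2R,3R,5E)-1-[(tert-butyldiphenylsilyl)oxy]-2,6-dimethyl-8-Dec-oct-5-en-3-yl methanesulfonate | C[C@H](CO[Si](c1ccccc1)(c1ccccc1)C(C)(C)C)[C@H](OS(C)(=O)=O)C/C=C(\C)CC[C@@]1(C)C2=CCCC(C)(C)[C@@H]2CC[C@H]1C
F3 | step 18 | (2R,3R)-1-[(tert-butyldiphenylsilyl)oxy]-2,6-dimethyl-8-Dec-6-[(triethylsilyl)peroxy]octan-3-yl methanesulfonate (both C6 epimers) | C[C@H](CO[Si](c1ccccc1)(c1ccccc1)C(C)(C)C)[C@H](OS(C)(=O)=O)CCC(C)(OO[Si](CC)(CC)CC)CC[C@@]1(C)C2=CCCC(C)(C)[C@@H]2CC[C@H]1C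
F4 | step 18 | (3S,6S)-3-{(2R)-1-[(tert-butyldiphenylsilyl)oxy]propan-2-yl}-6-methyl-6-(2-Dec-ethyl)-1,2-dioxane | C[C@H](CO[Si](c1ccccc1)(c1ccccc1)C(C)(C)C)[C@@H]1CC[C@](C)(CC[C@@]2(C)C3=CCCC(C)(C)[C@@H]3CC[C@H]2C)OO1
F5 | step 20 | O-[(3S,5S,6R)-3-{(2R)-1-[(tert-butyldiphenylsilyl)oxy]propan-2-yl}-6-methyl-6-(2-Dec-ethyl)-1,2-dioxan-5-yl] 1H-imidazole-1-carbothioate | C[C@H](CO[Si](c1ccccc1)(c1ccccc1)C(C)(C)C)[C@@H]1C[C@H](OC(=S)n2ccnc2)[C@@](C)(CC[C@@]2(C)C3=CCCC(C)(C)[C@@H]3CC[C@H]2C)OO1
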